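**Retrosynthetic overview**

1. Reading of the target (benzofuran locants; ring A = benzo ring, ring B = O1–C2–C3–C3a–C7a, ring C = 3,5-dimethoxy-4-oxyphenyl on C2, ring D = guaiacyl). Ring B is cis-(2R,3R), the contra-thermodynamic isomer, and the glycerol unit on the 4-oxygen of ring C is erythro-(1R,2S). Rings A, C and D are bought; ring B is the only ring made and is closed last.
2. Key disconnection C2–C3. Ring B comes from an open aryl benzyl ether by an enantio- and cis-selective intramolecular C–H insertion of a donor/acceptor rhodium carbene placed on C3. C3 is raised to a diazo ester, and the ester carbon is the later CH2OH.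
3. Enabling feature: C2 is bonded to O1 and to ring C. In the open form it is therefore an ArO–CH2–Ar methylene whose C–H bonds are activated twice (alpha to O1, benzylic to the electron-rich ring C) and lie 1,5 to C3 across O1–C7a–C3a. The cis relation needs exactly such a kinetic, neutral closure.
4. Precursor assembly: O1–C2 by Mitsunobu etherification of an ortho-iodophenol (ring A, from methyl dihydroferulate) with a syringyl alcohol derivative. C3a–C3 by palladium-catalysed coupling of the aryl iodide with ethyl diazoacetate.
5. Side chain: Evans syn aldol of the ring C aryloxyacetyl imide with O-silyl vanillin, then Mitsunobu inversion of the benzylic carbinol (threo to erythro). End game: one i-Bu2AlH reduction of three esters and one fluoride step.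

Key step: step 11

Assumption: Rh2(S-PTTL)4 is taken to replace the benzylic hydrogen that leads to the (2R)-configured cis product, as expected from simpler 2-(benzyloxy)aryl diazoacetates; should the sense of induction be opposite on this substrate, the mirror-image catalyst Rh2(R-PTTL)4 is used without any other change.

**Step 1**
Reactants: 1 methyl 3-(4-hydroxy-3-methoxyphenyl)propanoate (methyl dihydroferulate)
Product: 2 methyl 3-(4-hydroxy-3-iodo-5-methoxyphenyl)propanoate
Conditions: NIS, TsOH·H2O (cat.), MeCN, 0 °C to rt
Reagents that add atoms: N-iodosuccinimide, O=C1CCC(=O)N1I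
Why: Electrophilic aromatic iodination: the free phenol is the strongest director, its para position carries the side chain and one ortho position the methoxy group, so iodine should enter the one free ortho carbon, the later C3a.

**Step 2**
Reactants: 3 (R)-4-benzyloxazolidin-2-one; 4 bromoacetyl bromide
Product: 6 (R)-4-benzyl-3-(2-bromoacetyl)oxazolidin-2-one, via lithium oxazolidinide 5 (not isolated)
Conditions: n-BuLi, THF, −78 °C; then 4, −78 to 0 °C
Reagents that add atoms: none
Why: N-Acylation of a lithiated Evans oxazolidinone: the acyl bromide end of 4 is far more electrophilic than its alkyl bromide end at low temperature, and the stereocentre of the auxiliary is not involved.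

**Step 3**
Reactants: 6 (R)-4-benzyl-3-(2-bromoacetyl)oxazolidin-2-one; 7 4-(hydroxymethyl)-2,6-dimethoxyphenol (syringyl alcohol)
Product: 8 (R)-4-benzyl-3-{2-[4-(hydroxymethyl)-2,6-dimethoxyphenoxy]acetyl}oxazolidin-2-one
Conditions: K2CO3, acetone, rt
Reagents that add atoms: none
Why: Williamson ether synthesis: only the phenol of 7 is deprotonated by K2CO3, and its phenoxide displaces the carbonyl-activated primary bromide by SN2 faster than it can attack the imide, while the benzylic alcohol stays free.

**Step 4**
Reactants: 8 aryloxyacetyl imide with free benzylic alcohol; 2 methyl 3-(4-hydroxy-3-iodo-5-methoxyphenyl)propanoate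
Product: 9 methyl 3-[4-({4-[2-((R)-4-benzyl-2-oxooxazolidin-3-yl)-2-oxoethoxy]-3,5-dimethoxyphenyl}methoxy)-3-iodo-5-methoxyphenyl]propanoate
Conditions: PPh3, DIAD, THF, 0 °C to rt
Reagents that add atoms: none
Why: Mitsunobu etherification: the primary benzylic alcohol of 8 is activated as its oxyphosphonium salt and displaced by the acidic, hindered iodophenol 2 under neutral conditions that spare imide and ester, which makes the O1–C2 bond and joins rings A and C.

**Step 5**
Reactants: 10 vanillin
Product: 11 3-methoxy-4-(triisopropylsilyloxy)benzaldehyde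
Conditions: TIPSCl, imidazole, DMF, rt
Reagents that add atoms: triisopropylsilyl chloride, CC(C)[Si](Cl)(C(C)C)C(C)C
Why: Standard silyl protection of a phenol; the bulky TIPS group is chosen so that the aryl silyl ether outlasts the borohydride, amine and Mitsunobu steps and still falls to fluoride at the end.

**Step 6**
Reactants: 9 aryl benzyl ether imide; 11 3-methoxy-4-(triisopropylsilyloxy)benzaldehyde
Product: 14 methyl 3-[4-({4-[(1S,2R)-3-((R)-4-benzyl-2-oxooxazolidin-3-yl)-1-hydroxy-1-(3-methoxy-4-triisopropylsilyloxyphenyl)-3-oxopropan-2-yl]oxy-3,5-dimethoxyphenyl}methoxy)-3-iodo-5-methoxyphenyl]propanoate (syn aldol adduct), via boron enolate 12 (not isolated), via boron aldolate 13 (not isolated)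
Conditions: Bu2BOTf, Et3N, CH2Cl2, −78 to 0 °C; 11, −78 to 0 °C; then pH 7 buffer, MeOH, aq. H2O2, 0 °C
Reagents that add atoms: none
Why: Evans syn aldol reaction: soft enolisation gives the (Z)-boron enolate 12, which adds to 11 through a Zimmerman–Traxler chair on the enolate face turned away from the benzyl group of the (R)-auxiliary, so that the ether-bearing carbon gets its final configuration and the carbinol carbon the syn (threo) one.

**Step 7**
Reactants: 14 syn aldol adduct
Product: 15 methyl 3-[4-({4-[(1S,2S)-1,3-dihydroxy-1-(3-methoxy-4-triisopropylsilyloxyphenyl)propan-2-yl]oxy-3,5-dimethoxyphenyl}methoxy)-3-iodo-5-methoxyphenyl]propanoate (threo diol)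
Conditions: NaBH4, THF–H2O, 0 °C to rt
Reagents that add atoms: none
Why: Reductive cleavage of the N-acyl oxazolidinone with NaBH4: the activated imide carbonyl is reduced much faster than the methyl ester, the aryl iodide is inert, no stereocentre is touched and the auxiliary 3 is recovered.

**Step 8**
Reactants: 15 threo diol
Product: 16 primary TBS ether of 15, (1S,2S)-3-(tert-butyldimethylsilyloxy)-1-hydroxy series
Conditions: TBSCl, imidazole, CH2Cl2, 0 °C
Reagents that add atoms: tert-butyldimethylsilyl chloride, CC(C)(C)[Si](C)(C)Cl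
Why: Selective silylation: the unhindered primary alcohol reacts far faster with TBSCl than the secondary benzylic alcohol flanked by the bulky aryloxy group.

**Step 9**
Reactants: 16 threo mono-TBS ether
Product: 17 methyl 3-[4-({4-[(1R,2S)-3-(tert-butyldimethylsilyloxy)-1-(3-methoxy-4-triisopropylsilyloxyphenyl)-1-(4-nitrobenzoyloxy)propan-2-yl]oxy-3,5-dimethoxyphenyl}methoxy)-3-iodo-5-methoxyphenyl]propanoate (erythro ester)
Conditions: 4-O2NC6H4CO2H, PPh3, DIAD, toluene, −20 °C to rt
Reagents that add atoms: 4-nitrobenzoic acid, OC(=O)c1ccc(cc1)[N+](=O)[O-]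
Why: Mitsunobu inversion: SN2 displacement of the oxyphosphonium salt by the acidic 4-nitrobenzoic acid inverts the benzylic carbinol from S to R, which turns the threo into the erythro series, and the ester formed serves as protecting group up to step 12.

**Step 10**
Reactants: 17 erythro aryl iodide; 18 ethyl diazoacetate
Product: 19 ethyl 2-diazo-2-[2-(benzylic oxy)-3-methoxy-5-(3-methoxy-3-oxopropyl)phenyl]acetate, that is 17 with iodine replaced by C(=N2)CO2Et
Conditions: Pd(PPh3)4 (cat.), Ag2CO3 (0.5 equiv), Et3N, toluene, rt
Reagents that add atoms: none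
Why: Palladium-catalysed cross-coupling of an aryl iodide with the C–H bond of a diazoacetate: oxidative addition of 17 to zerovalent palladium, base- and silver-assisted palladation of the diazo carbon of 18 and reductive elimination at room temperature should give the aryldiazoacetate with the diazo group retained and all esters and silyl ethers untouched.

**Step 11**
Reactants: 19 aryldiazoacetate
Product: 21 ethyl (2R,3S)-2-{4-[(1R,2S)-3-(tert-butyldimethylsilyloxy)-1-(3-methoxy-4-triisopropylsilyloxyphenyl)-1-(4-nitrobenzoyloxy)propan-2-yl]oxy-3,5-dimethoxyphenyl}-7-methoxy-5-(3-methoxy-3-oxopropyl)-2,3-dihydro-1-benzofuran-3-carboxylate (cis), via rhodium carbene 20 (not isolated)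
Conditions: Rh2(S-PTTL)4 [dirhodium tetrakis(N-phthaloyl-(S)-tert-leucinate), 1 mol %], 4 Å MS, toluene, −60 °C
Reagents that add atoms: none
Why: Rh2(S-PTTL)4 expels N2 from 19 to give the electrophilic donor/acceptor rhodium carbene 20 at C3 (donor ring A, acceptor CO2Et), which takes up a C2–H bond through a concerted but asynchronous, hydride-transfer-like three-centre transition state in which the positive charge building at C2 is stabilised by O1 and by the 4-alkoxy-3,5-dimethoxyphenyl ring C. The closest known reaction type is the enantio- and cis-selective intramolecular C–H insertion of 2-(benzyloxy)phenyl diazoacetates with dirhodium tetrakis(N-phthaloyl amino acid carboxylate) catalysts, so a known reaction is applied here to a new molecule. Ring B is closed by 1,5-insertion (five-membered transition-state array C3–C3a–C7a–O1–C2) with formation of the C2–C3 bond, and no other ring forms. C2 is set by the chiral carboxylate pocket, which selects one of the two diastereotopic benzylic hydrogens and replaces it with retention, and C3 is set in the same event because the new C–C and C–H bonds are made on one face of the carbene carbon; the cis relation is kinetic, ring C and the ester both pointing away from the phthalimide wall, and it should survive because the medium is neutral, aprotic and cold. The step needs site selectivity over the other C–H bonds (OCH3, CH2OTBS, the carbinol CH of the nitrobenzoate), over attack on the electron-rich arenes and over carbene dimerisation, and the substrate secures it because only C2–H lies 1,5 to the carbene, it is the most hydridic C–H bond present and every O–H group is masked. Catalyst control is expected to override the distant side-chain stereocentres, and any minor isomer is a diastereomer and thus removable.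

**Step 12**
Reactants: 21 cis ester
Product: 22 (1R,2S)-3-(tert-butyldimethylsilyloxy)-2-{4-[(2R,3R)-3-(hydroxymethyl)-5-(3-hydroxypropyl)-7-methoxy-2,3-dihydro-1-benzofuran-2-yl]-2,6-dimethoxyphenoxy}-1-(3-methoxy-4-triisopropylsilyloxyphenyl)propan-1-ol
Conditions: i-Bu2AlH (DIBAL-H, excess), CH2Cl2, −78 to 0 °C; aq. KNaC4H4O6 (potassium sodium tartrate)
Reagents that add atoms: none
Why: Ester reduction with i-Bu2AlH: the Lewis-acidic, non-basic hydride reduces the C3 ester at low temperature faster than it can enolise, so the cis relation is kept, and the same operation turns the side-chain methyl ester into the hydroxypropyl group and cleaves the 4-nitrobenzoate while the silyl ethers stay.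

**Step 13**
Reactants: 22 bis-silyl ether
Product: 23 (1R,2S)-1-(4-hydroxy-3-methoxyphenyl)-2-{4-[(2R,3R)-3-(hydroxymethyl)-5-(3-hydroxypropyl)-7-methoxy-2,3-dihydro-1-benzofuran-2-yl]-2,6-dimethoxyphenoxy}propane-1,3-diol (target)
Conditions: Bu4NF, AcOH, THF, 0 °C to rt
Reagents that add atoms: none
Why: Fluoride-mediated desilylation: buffered Bu4NF removes the alkyl TBS and the aryl TIPS group in one operation under nearly neutral conditions, which avoids acid-induced ionisation at C2 of ring B (cis to trans) and at the benzylic carbinol.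

**Compound list**

1 | methyl 3-(4-hydroxy-3-methoxyphenyl)propanoate | COC(=O)CCc1ccc(O)c(OC)c1 | starting material
2 | methyl 3-(4-hydroxy-3-iodo-5-methoxyphenyl)propanoate | COC(=O)CCc1cc(I)c(O)c(OC)c1 | intermediate
3 | (R)-4-benzyloxazolidin-2-one | O=C1OC[C@@H](Cc2ccccc2)N1 | starting material
4 | bromoacetyl bromide | BrCC(Br)=O | starting material
5 | lithium salt of 3 (lithium oxazolidinide) | [Li+].O=C1OC[C@@H](Cc2ccccc2)[N-]1 | intermediate
6 | (R)-4-benzyl-3-(2-bromoacetyl)oxazolidin-2-one | O=C1OC[C@@H](Cc2ccccc2)N1C(=O)CBr | intermediate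
7 | 4-(hydroxymethyl)-2,6-dimethoxyphenol (syringyl alcohol) | COc1cc(CO)cc(OC)c1O | starting material
8 | (R)-4-benzyl-3-{2-[4-(hydroxymethyl)-2,6-dimethoxyphenoxy]acetyl}oxazolidin-2-one | O=C1OC[C@@H](Cc2ccccc2)N1C(=O)COc1c(OC)cc(CO)cc1OC | intermediate
9 | aryl benzyl ether imide (rings A and C joined, aryl iodide) | COC(=O)CCc1cc(I)c(OCc2cc(OC)c(OCC(=O)N3C(=O)OC[C@H]3Cc3ccccc3)c(OC)c2)c(OC)c1 | intermediate
10 | vanillin | COc1cc(C=O)ccc1O | starting material
11 | 3-methoxy-4-(triisopropylsilyloxy)benzaldehyde | COc1cc(C=O)ccc1O[Si](C(C)C)(C(C)C)C(C)C | intermediate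
12 | (Z)-dibutylboron enolate of 9 | CCCCB(CCCC)O/C(=C\Oc1c(OC)cc(COc2c(I)cc(CCC(=O)OC)cc2OC)cc1OC)N1C(=O)OC[C@H]1Cc1ccccc1 | intermediate
13 | dibutylboron aldolate of 14 | COc1cc([C@H](OB(CCCC)CCCC)[C@H](C(=O)N2C(=O)OC[C@H]2Cc2ccccc2)Oc2c(OC)cc(COc3c(I)cc(CCC(=O)OC)cc3OC)cc2OC)ccc1O[Si](C(C)C)(C(C)C)C(C)C | intermediate
14 | syn aldol adduct, (1S,2R) in the 3-oxopropan-2-yl unit | COc1cc([C@H](O)[C@H](C(=O)N2C(=O)OC[C@H]2Cc2ccccc2)Oc2c(OC)cc(COc3c(I)cc(CCC(=O)OC)cc3OC)cc2OC)ccc1O[Si](C(C)C)(C(C)C)C(C)C | intermediate
15 | threo-(1S,2S) 1,3-diol | COc1cc([C@H](O)[C@H](CO)Oc2c(OC)cc(COc3c(I)cc(CCC(=O)OC)cc3OC)cc2OC)ccc1O[Si](C(C)C)(C(C)C)C(C)C | intermediate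
16 | threo-(1S,2S) primary TBS ether | COc1cc([C@H](O)[C@H](CO[Si](C)(C)C(C)(C)C)Oc2c(OC)cc(COc3c(I)cc(CCC(=O)OC)cc3OC)cc2OC)ccc1O[Si](C(C)C)(C(C)C)C(C)C | intermediate
17 | erythro-(1R,2S) 4-nitrobenzoate, aryl iodide | COc1cc([C@@H](OC(=O)c2ccc(cc2)[N+](=O)[O-])[C@H](CO[Si](C)(C)C(C)(C)C)Oc2c(OC)cc(COc3c(I)cc(CCC(=O)OC)cc3OC)cc2OC)ccc1O[Si](C(C)C)(C(C)C)C(C)C | intermediate
18 | ethyl diazoacetate | CCOC(=O)C=[N+]=[N-] | starting material
19 | ethyl aryldiazoacetate | COc1cc([C@@H](OC(=O)c2ccc(cc2)[N+](=O)[O-])[C@H](CO[Si](C)(C)C(C)(C)C)Oc2c(OC)cc(COc3c(C(=[N+]=[N-])C(=O)OCC)cc(CCC(=O)OC)cc3OC)cc2OC)ccc1O[Si](C(C)C)(C(C)C)C(C)C | intermediate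
20 | rhodium carbene from 19 (dirhodium core and its four carboxylate ligands abbreviated to one Rh atom in the SMILES) | COc1cc([C@@H](OC(=O)c2ccc(cc2)[N+](=O)[O-])[C@H](CO[Si](C)(C)C(C)(C)C)Oc2c(OC)cc(COc3c(C(=[Rh])C(=O)OCC)cc(CCC(=O)OC)cc3OC)cc2OC)ccc1O[Si](C(C)C)(C(C)C)C(C)C | intermediate
21 | ethyl cis-(2R,3S)-2-aryl-2,3-dihydro-1-benzofuran-3-carboxylate | COc1cc([C@@H](OC(=O)c2ccc(cc2)[N+](=O)[O-])[C@H](CO[Si](C)(C)C(C)(C)C)Oc2c(OC)cc([C@@H]3Oc4c(OC)cc(CCC(=O)OC)cc4[C@@H]3C(=O)OCC)cc2OC)ccc1O[Si](C(C)C)(C(C)C)C(C)C | intermediate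
22 | triol with TBS and TIPS ethers, cis-(2R,3R) ring B | COc1cc([C@@H](O)[C@H](CO[Si](C)(C)C(C)(C)C)Oc2c(OC)cc([C@@H]3Oc4c(OC)cc(CCCO)cc4[C@@H]3CO)cc2OC)ccc1O[Si](C(C)C)(C(C)C)C(C)C | intermediate
23 | CNP0301567.1 | COc1cc([C@@H](O)[C@H](CO)Oc2c(OC)cc([C@@H]3Oc4c(OC)cc(CCCO)cc4[C@@H]3CO)cc2OC)ccc1O | target

**Step count**

Total step count: 13.
Longest linear sequence: 11 steps (steps 2, 3, 4, 6, 7, 8, 9, 10, 11, 12, 13).

**The three steps most likely to fail**

**1. Step 11.**
- What may go wrong: the catalyst may discriminate poorly between the two diastereotopic C2–H bonds. The 7-methoxy group next to O1 could twist the benzyloxy group out of the conformation known from simpler substrates, or the catalyst could be mismatched with the side-chain stereocentres. Partial leakage into the trans series is a second concern.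
- Fallback (a covalently bound auxiliary shares the stereocontrol with the catalyst):
  - Commercial pantolactone of the enantiomeric series that gives (2R,3S)-F4 is acylated with 4 and pyridine to pantolactonyl bromoacetate F1.
  - N,N'-Ditosylhydrazine and DBU turn it into pantolactonyl diazoacetate F2.
  - The fallback sets out from 17, which is coupled with F2 under the conditions of step 10 to the pantolactonyl aryldiazoacetate F3.
  - Insertion with Rh2(S-PTTL)4, or with the bulky achiral Rh2(O2CCPh3)4, should give the cis pantolactonyl ester F4.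
  - The carbonyl group of the alpha-acyloxy lactone leans on the carbene and biases its faces. The unwanted isomers now differ at a stereocentre next to the C3 carboxyl group, which should make crystallisation or chromatography effective. The pantolactone enantiomer is chosen to reinforce the catalyst.
  - Excess i-Bu2AlH as in step 12 removes the auxiliary together with the other esters, and the fallback comes back to the route at 22.

**2. Step 10.**
- What may go wrong: oxidative addition and palladation may be slow at the electron-rich, ortho-alkoxy aryl iodide, so that palladium-induced loss of nitrogen from the diazo compounds takes over.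
- Fallback (carbon first, diazo group second):
  - It sets out from 17. Negishi-type coupling with the commercial Reformatsky reagent BrZnCH2CO2Et (Pd(dba)2, Q-Phos, THF, rt) should give the ethyl arylacetate F5.
  - Regitz diazo transfer with 4-acetamidobenzenesulfonyl azide and DBU in MeCN acts only on the acidic arylacetate CH2 and not on the aliphatic ester. It comes back to the route at 19.

**3. Step 9.**
- What may go wrong: the electron-rich benzylic oxyphosphonium salt may ionise, so that substitution proceeds with partial retention, or elimination toward the enol ether may occur.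
- Fallback (redox inversion in place of SN2):
  - It sets out from 16. Buffered Dess–Martin periodinane gives the (S)-alpha-aryloxy ketone F6.
  - Chelation-controlled reduction with Zn(BH4)2 in Et2O at low temperature delivers hydride from the face of the chelate that bears the small hydrogen and should give the erythro alcohol F7. Any threo material formed is 16 itself and is recycled.
  - Acylation with 4-nitrobenzoyl chloride, Et3N and DMAP comes back to the route at 17.

**Further compounds**

F1 | step 11 | pantolactonyl bromoacetate (the auxiliary, one enantiomer, is drawn without its configuration throughout F1–F4) | BrCC(=O)OC1C(=O)OCC1(C)C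
F2 | step 11 | pantolactonyl diazoacetate | [N-]=[N+]=CC(=O)OC1C(=O)OCC1(C)C
F3 | step 11 | pantolactonyl aryldiazoacetate | COc1cc([C@@H](OC(=O)c2ccc(cc2)[N+](=O)[O-])[C@H](CO[Si](C)(C)C(C)(C)C)Oc2c(OC)cc(COc3c(C(=[N+]=[N-])C(=O)OC4C(=O)OCC4(C)C)cc(CCC(=O)OC)cc3OC)cc2OC)ccc1O[Si](C(C)C)(C(C)C)C(C)C
F4 | step 11 | cis-(2R,3S) pantolactonyl 2,3-dihydro-1-benzofuran-3-carboxylate | COc1cc([C@@H](OC(=O)c2ccc(cc2)[N+](=O)[O-])[C@H](CO[Si](C)(C)C(C)(C)C)Oc2c(OC)cc([C@@H]3Oc4c(OC)cc(CCC(=O)OC)cc4[C@@H]3C(=O)OC5C(=O)OCC5(C)C)cc2OC)ccc1O[Si](C(C)C)(C(C)C)C(C)C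
F5 | step 10 | ethyl arylacetate | COc1cc([C@@H](OC(=O)c2ccc(cc2)[N+](=O)[O-])[C@H](CO[Si](C)(C)C(C)(C)C)Oc2c(OC)cc(COc3c(CC(=O)OCC)cc(CCC(=O)OC)cc3OC)cc2OC)ccc1O[Si](C(C)C)(C(C)C)C(C)C
F6 | step 9 | (S)-alpha-aryloxy ketone | COc1cc(C(=O)[C@H](CO[Si](C)(C)C(C)(C)C)Oc2c(OC)cc(COc3c(I)cc(CCC(=O)OC)cc3OC)cc2OC)ccc1O[Si](C(C)C)(C(C)C)C(C)C
F7 | step 9 | erythro-(1R,2S) alcohol | COc1cc([C@@H](O)[C@H](CO[Si](C)(C)C(C)(C)C)Oc2c(OC)cc(COc3c(I)cc(CCC(=O)OC)cc3OC)cc2OC)ccc1O[Si](C(C)C)(C(C)C)C(C)C
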